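The route rests on cutting the bond between side-chain methylene C1' and the fully substituted carbon C2 of the pyran ring. C2 bears ring oxygen O1 and the sp2 carbon C3, so it can be made as an α-oxygenated propargylic carbanion: the lithiated carbamate of an (R)-4-arylbut-3-yn-2-ol captures the pinacol boronate of the complete polyprenyl chain, and a stereospecific 1,2-metallate shift moves C1' from boron to C2, after which boron is exchanged for the oxygen that becomes O1. The precursor is therefore acyclic: an aryl-alkynyl carbamate and a homoallylic boronic ester. Semi-hydrogenation and palladium-catalysed aryl ether formation then close the pyran ring.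

Key step: step 13

Assumption: the lithiated propargylic carbamate is taken to be borylated by the pinacol boronic ester with retention of configuration, as is usual for secondary carbamates; if inversion prevailed, the enantiomeric butynol would be used in step 11.

Locants used below: C1'–C24' for the side chain counted from the chromene, C2/C3/C4/C4a/C8a/O1 for the chromene.

**Phosphonate fragment**

Step 1
Reactants: 1 geranyl bromide
Product: 2 phenyl (3E)-4,8-dimethylnona-3,7-dien-1-yl sulfide
Conditions: PhSMe, n-BuLi, DABCO, THF, 0 °C; then 1, −78 °C to rt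
Reagents that add atoms: thioanisole, CSc1ccccc1
Why: SN2 alkylation of the sulfur-stabilised carbanion (phenylthio)methyllithium at the primary allylic bromide should add one carbon without moving or isomerising the E-olefin (carbanion alkylation).

Step 2
Reactants: 2 phenyl homogeranyl sulfide
Product: 3 homogeranyl iodide, (3E)-1-iodo-4,8-dimethylnona-3,7-diene
Conditions: MeI, NaI, DMF, 75 °C
Reagents that add atoms: methyl iodide, CI
Why: S-methylation gives a methylsulfonium salt whose unhindered primary carbon is attacked by iodide with loss of thioanisole, a dealkylative sulfide-to-iodide exchange (SN2) that leaves the trisubstituted olefins alone.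

Step 3
Reactants: 4 tert-butyl 2-(diethoxyphosphoryl)acetate; 3 homogeranyl iodide
Product: 5 tert-butyl (5E)-2-(diethoxyphosphoryl)-6,10-dimethylundeca-5,9-dienoate (racemic)
Conditions: NaH, DMSO, rt; then 3, 50 °C
Reagents that add atoms: none
Why: the sodium salt of the phosphonoacetate should be C-alkylated by the primary iodide (SN2 alkylation of a stabilised carbanion), the tert-butyl ester being inert to the base.

**Chain boronic ester**

Step 4
Reactants: 6 (2E,6E,10E)-geranylgeraniol
Product: 7 (2E,6E,10E)-geranylgeranyl acetate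
Conditions: Ac2O, pyridine, DMAP (cat.), CH2Cl2, 0 °C to rt
Reagents that add atoms: acetic anhydride, CC(=O)OC(C)=O
Why: DMAP-catalysed O-acetylation (acyl transfer), which also deactivates the 2,3-olefin towards the electrophilic bromine used next.

Step 5
Reactants: 7 geranylgeranyl acetate
Product: 9 (2E,6E,10E)-14,15-epoxy-3,7,11,15-tetramethylhexadeca-2,6,10-trien-1-ol (racemic epoxide), via bromohydrin acetate 8 (not isolated)
Conditions: NBS, THF/H2O, 0 °C; then K2CO3, MeOH, rt
Reagents that add atoms: water, O; N-bromosuccinimide, O=C1CCC(=O)N1Br (bromine of intermediate 8 only)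
Why: in aqueous THF the terminal trisubstituted olefin, the most exposed and electron-rich one, should take up bromonium ion and water selectively (bromohydrin formation), after which K2CO3 in methanol closes the epoxide by intramolecular Williamson reaction and removes the acetate by transesterification.

Step 6
Reactants: 9 epoxy alcohol
Product: 10 (4E,8E,12E)-14-hydroxy-4,8,12-trimethyltetradeca-4,8,12-trienal
Conditions: H5IO6, THF/Et2O, 0 °C
Reagents that add atoms: none
Why: periodic acid opens the trisubstituted epoxide and cleaves the resulting glycol in one operation (oxidative glycol cleavage), which should give the trisnor aldehyde and acetone without touching the allylic alcohol.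

Step 7
Reactants: 10 hydroxy aldehyde; 5 phosphonate
Product: 11 tert-butyl (2E,6E,10E,14E)-2-[(3E)-4,8-dimethylnona-3,7-dien-1-yl]-16-hydroxy-6,10,14-trimethylhexadeca-2,6,10,14-tetraenoate
Conditions: 5, NaH, THF, 0 °C; then 10, 0 °C to rt
Reagents that add atoms: none
Why: Horner–Wadsworth–Emmons olefination with the α-branched phosphonate and bulky ester should favour the E-enoate, in which the ester is trans to the aldehyde-derived chain, which is the geometry of the hydroxymethyl-bearing C15'=C16' olefin of the target; a minor Z-isomer would be removed by chromatography.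

Step 8
Reactants: 11 hydroxy enoate
Product: 12 tert-butyl (2E,6E,10E,14E)-16-bromo-2-[(3E)-4,8-dimethylnona-3,7-dien-1-yl]-6,10,14-trimethylhexadeca-2,6,10,14-tetraenoate
Conditions: CBr4, PPh3, CH2Cl2, 0 °C
Reagents that add atoms: carbon tetrabromide, BrC(Br)(Br)Br
Why: Appel bromination should convert the primary allylic alcohol into the bromide under neutral conditions, without allylic transposition and without loss of the tert-butyl ester.

Step 9
Reactants: 12 allylic bromide
Product: 13 tert-butyl (2E,6E,10E,14E)-2-[(3E)-4,8-dimethylnona-3,7-dien-1-yl]-6,10,14-trimethyl-17-(4,4,5,5-tetramethyl-1,3,2-dioxaborolan-2-yl)heptadeca-2,6,10,14-tetraenoate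
Conditions: CH2(Bpin)2, NaOt-Bu, THF, 0 °C to rt
Reagents that add atoms: bis(4,4,5,5-tetramethyl-1,3,2-dioxaborolan-2-yl)methane, CC1(C)OB(CB2OC(C)(C)C(C)(C)O2)OC1(C)C
Why: tert-butoxide-induced deborylation of the geminal bis(boronate) gives an α-boryl carbanion that should displace the primary allylic bromide in the SN2 sense (deborylative alkylation), installing C1' together with its boron handle, the fully substituted γ-carbon disfavouring SN2' attack and the tert-butyl ester being immune to transesterification.

**Aryl-alkynyl carbamate**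

Step 10
Reactants: 14 4-chloro-3-iodophenol
Product: 15 (4-chloro-3-iodophenoxy)tri(propan-2-yl)silane
Conditions: i-Pr3SiCl, imidazole, DMF, rt
Reagents that add atoms: chlorotri(propan-2-yl)silane, CC(C)[Si](Cl)(C(C)C)C(C)C
Why: imidazole-promoted O-silylation of the phenol gives a silyl ether that tolerates alkyllithium base, carbonate base and hydride.

Step 11
Reactants: 16 (R)-but-3-yn-2-ol; 15 aryl iodide
Product: 17 (2R)-4-[2-chloro-5-(triisopropylsilyloxy)phenyl]but-3-yn-2-ol
Conditions: Pd(PPh3)2Cl2 (cat.), CuI (cat.), Et3N, THF, rt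
Reagents that add atoms: none
Why: Sonogashira coupling, in which zerovalent palladium inserts into the C–I bond far faster than into the C–Cl bond, so the chloride is kept as the later ring-closure handle and the carbinol stereocenter is untouched.

Step 12
Reactants: 17 propargylic alcohol
Product: 18 (2R)-4-[2-chloro-5-(triisopropylsilyloxy)phenyl]but-3-yn-2-yl N,N-diisopropylcarbamate
Conditions: i-Pr2NCOCl, Et3N, toluene, 100 °C
Reagents that add atoms: N,N-diisopropylcarbamoyl chloride, CC(C)N(C(C)C)C(Cl)=O
Why: O-carbamoylation (acyl substitution at the carbamoyl chloride) installs the directing and leaving group for the lithiation–borylation without touching the stereocenter.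

**Union and endgame**

Step 13
Reactants: 18 aryl-alkynyl carbamate; 13 chain boronic ester
Product: 22 (18S)-tertiary propargylic alcohol carrying the whole chain and the arene, via lithiated carbamate 19 (not isolated), via lithium boronate 20 (not isolated), via tertiary boronic ester 21 (not isolated)
Conditions: 18, s-BuLi, TMEDA, Et2O, −78 °C; then 13, −78 °C to rt; then H2O2, aq NaOH, THF, 0 °C
Reagents that add atoms: hydrogen peroxide, OO
Why: Carbamate-directed deprotonation by s-BuLi removes the propargylic hydrogen with retention to give organolithium 19, which is borylated by the primary boronic ester 13 with retention to give boronate 20; on warming, C1' migrates from boron to the adjacent carbon anti to the departing carbamate (1,2-metallate rearrangement), forming the C1'–C2 bond in boronic ester 21, whose C–B bond is then oxidised with retention to the C–O bond of 22. The closest known reaction type is the lithiation–borylation of secondary propargylic carbamates with pinacol boronic esters, which gives tertiary propargylic boronic esters. No ring is closed in this step. The new fully substituted stereocenter is set by substrate control: the configuration of the (R)-carbinol carbon of 18 is transferred through these stereodefined events and should give the (S)-alcohol. The step needs chemoselectivity (α-lithiation instead of attack at the aryl halide, boronate formation instead of addition to the enoate) and borylation at the carbinol carbon and not at the allenyl terminus; these are secured by a chloride in place of a bromide on the arene, by a short lithiation at −78 °C, by the hindered α-branched tert-butyl enoate and by the unhindered primary boronic ester.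

Step 14
Reactants: 22 tertiary propargylic alcohol
Product: 23 (18S,19Z)-tertiary allylic alcohol (Z-styrenyl alkene)
Conditions: H2 (1 atm), Pd/CaCO3 poisoned with Pb(OAc)2, quinoline, EtOAc, rt
Reagents that add atoms: none
Why: Lindlar semi-hydrogenation adds hydrogen syn to the alkyne only, which should give the Z-alkene that places the tertiary hydroxyl next to the C–Cl carbon, while trisubstituted olefins, enoate and aryl chloride are inert.

Step 15
Reactants: 23 Z-allylic alcohol
Product: 24 tert-butyl (2E,6E,10E,14E)-2-[(3E)-4,8-dimethylnona-3,7-dien-1-yl]-6,10,14-trimethyl-17-[(2S)-2-methyl-6-(triisopropylsilyloxy)-2H-chromen-2-yl]heptadeca-2,6,10,14-tetraenoate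
Conditions: Pd(OAc)2 (cat.), t-BuXPhos, Cs2CO3, toluene, 90 °C
Reagents that add atoms: none
Why: intramolecular palladium-catalysed C–O coupling (Buchwald–Hartwig etherification): zerovalent palladium inserts into the C–Cl bond, the tertiary alkoxide binds and reductive elimination forms the O1–C8a bond and thus the pyran ring, with C2 untouched (configuration retained) and no β-hydrogen on the alkoxide carbon to divert the catalyst.

Step 16
Reactants: 24 chromene tert-butyl ester
Product: 25 (2E,6E,10E,14E)-2-[(3E)-4,8-dimethylnona-3,7-dien-1-yl]-6,10,14-trimethyl-17-[(2S)-2-methyl-6-(triisopropylsilyloxy)-2H-chromen-2-yl]heptadeca-2,6,10,14-tetraen-1-ol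
Conditions: i-Bu2AlH, CH2Cl2, −78 °C to 0 °C; aq potassium sodium tartrate
Reagents that add atoms: none
Why: 1,2-reduction of the α,β-unsaturated ester by the aluminium hydride should give the primary allylic alcohol with the olefin geometry intact (ester reduction), the chromene olefin and aryl silyl ether being inert.

Step 17
Reactants: 25 silyl-protected chromene alcohol
Product: 26 (2S)-2-[(3E,7E,11E,15E,19E)-16-(hydroxymethyl)-4,8,12,20,24-pentamethylpentacosa-3,7,11,15,19,23-hexaen-1-yl]-2-methyl-2H-chromen-6-ol (target)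
Conditions: n-Bu4NF, THF, 0 °C, argon
Reagents that add atoms: none
Why: fluoride-induced cleavage of the aryl silyl ether (desilylation) should free the 6-hydroxyl under non-acidic conditions that leave the chromene, the polyene and the allylic alcohol unchanged.

**Compound list**

1 | geranyl bromide, (2E)-1-bromo-3,7-dimethylocta-2,6-diene | CC(C)=CCC/C(C)=C/CBr | starting material
2 | phenyl (3E)-4,8-dimethylnona-3,7-dien-1-yl sulfide | CC(C)=CCC/C(C)=C/CCSc1ccccc1 | intermediate
3 | homogeranyl iodide, (3E)-1-iodo-4,8-dimethylnona-3,7-diene | CC(C)=CCC/C(C)=C/CCI | intermediate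
4 | tert-butyl 2-(diethoxyphosphoryl)acetate | CCOP(=O)(OCC)CC(=O)OC(C)(C)C | starting material
5 | tert-butyl (5E)-2-(diethoxyphosphoryl)-6,10-dimethylundeca-5,9-dienoate (racemic) | CCOP(=O)(OCC)C(CC/C=C(\C)CCC=C(C)C)C(=O)OC(C)(C)C | intermediate
6 | (2E,6E,10E)-geranylgeraniol | CC(C)=CCC/C(C)=C/CC/C(C)=C/CC/C(C)=C/CO | starting material
7 | (2E,6E,10E)-geranylgeranyl acetate | CC(C)=CCC/C(C)=C/CC/C(C)=C/CC/C(C)=C/COC(C)=O | intermediate
8 | (2E,6E,10E)-14-bromo-15-hydroxy-3,7,11,15-tetramethylhexadeca-2,6,10-trien-1-yl acetate (racemic) | CC(C)(O)C(Br)CC/C(C)=C/CC/C(C)=C/CC/C(C)=C/COC(C)=O | intermediate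
9 | (2E,6E,10E)-14,15-epoxy-3,7,11,15-tetramethylhexadeca-2,6,10-trien-1-ol (racemic epoxide) | CC1(C)OC1CC/C(C)=C/CC/C(C)=C/CC/C(C)=C/CO | intermediate
10 | (4E,8E,12E)-14-hydroxy-4,8,12-trimethyltetradeca-4,8,12-trienal | O=CCC/C(C)=C/CC/C(C)=C/CC/C(C)=C/CO | intermediate
11 | tert-butyl (2E,6E,10E,14E)-2-[(3E)-4,8-dimethylnona-3,7-dien-1-yl]-16-hydroxy-6,10,14-trimethylhexadeca-2,6,10,14-tetraenoate | CC(C)=CCC/C(C)=C/CC/C(=C\CC/C(C)=C/CC/C(C)=C/CC/C(C)=C/CO)C(=O)OC(C)(C)C | intermediate
12 | tert-butyl (2E,6E,10E,14E)-16-bromo-2-[(3E)-4,8-dimethylnona-3,7-dien-1-yl]-6,10,14-trimethylhexadeca-2,6,10,14-tetraenoate | CC(C)=CCC/C(C)=C/CC/C(=C\CC/C(C)=C/CC/C(C)=C/CC/C(C)=C/CBr)C(=O)OC(C)(C)C | intermediate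
13 | tert-butyl (2E,6E,10E,14E)-2-[(3E)-4,8-dimethylnona-3,7-dien-1-yl]-6,10,14-trimethyl-17-(4,4,5,5-tetramethyl-1,3,2-dioxaborolan-2-yl)heptadeca-2,6,10,14-tetraenoate | CC(C)=CCC/C(C)=C/CC/C(=C\CC/C(C)=C/CC/C(C)=C/CC/C(C)=C/CCB1OC(C)(C)C(C)(C)O1)C(=O)OC(C)(C)C | intermediate
14 | 4-chloro-3-iodophenol | Oc1ccc(Cl)c(I)c1 | starting material
15 | (4-chloro-3-iodophenoxy)tri(propan-2-yl)silane | CC(C)[Si](Oc1ccc(Cl)c(I)c1)(C(C)C)C(C)C | intermediate
16 | (R)-but-3-yn-2-ol | C[C@@H](O)C#C | starting material
17 | (2R)-4-[2-chloro-5-(triisopropylsilyloxy)phenyl]but-3-yn-2-ol | C[C@@H](O)C#Cc1cc(O[Si](C(C)C)(C(C)C)C(C)C)ccc1Cl | intermediate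
18 | (2R)-4-[2-chloro-5-(triisopropylsilyloxy)phenyl]but-3-yn-2-yl N,N-diisopropylcarbamate | C[C@@H](OC(=O)N(C(C)C)C(C)C)C#Cc1cc(O[Si](C(C)C)(C(C)C)C(C)C)ccc1Cl | intermediate
19 | α-lithiated carbamate (lithium in place of the carbinol hydrogen of 18, configuration retained) | C[C@@]([Li])(OC(=O)N(C(C)C)C(C)C)C#Cc1cc(O[Si](C(C)C)(C(C)C)C(C)C)ccc1Cl | intermediate
20 | lithium boronate complex of 19 with 13 (boron bound to the carbamate carbon and to C1') | C[C@@]([B-]1(CC/C=C(\C)CC/C=C(\C)CC/C=C(\C)CC/C=C(\CC/C=C(\C)CCC=C(C)C)C(=O)OC(C)(C)C)OC(C)(C)C(C)(C)O1)(OC(=O)N(C(C)C)C(C)C)C#Cc1cc(O[Si](C(C)C)(C(C)C)C(C)C)ccc1Cl.[Li+] | intermediate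
21 | tert-butyl (2E,6E,10E,14E,18R)-20-[2-chloro-5-(triisopropylsilyloxy)phenyl]-2-[(3E)-4,8-dimethylnona-3,7-dien-1-yl]-6,10,14,18-tetramethyl-18-(4,4,5,5-tetramethyl-1,3,2-dioxaborolan-2-yl)icosa-2,6,10,14-tetraen-19-ynoate | CC(C)=CCC/C(C)=C/CC/C(=C\CC/C(C)=C/CC/C(C)=C/CC/C(C)=C/CC[C@@](B1OC(C)(C)C(C)(C)O1)(C)C#Cc1cc(O[Si](C(C)C)(C(C)C)C(C)C)ccc1Cl)C(=O)OC(C)(C)C | intermediate
22 | tert-butyl (2E,6E,10E,14E,18S)-20-[2-chloro-5-(triisopropylsilyloxy)phenyl]-2-[(3E)-4,8-dimethylnona-3,7-dien-1-yl]-18-hydroxy-6,10,14,18-tetramethylicosa-2,6,10,14-tetraen-19-ynoate | CC(C)=CCC/C(C)=C/CC/C(=C\CC/C(C)=C/CC/C(C)=C/CC/C(C)=C/CC[C@@](O)(C)C#Cc1cc(O[Si](C(C)C)(C(C)C)C(C)C)ccc1Cl)C(=O)OC(C)(C)C | intermediate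
23 | tert-butyl (2E,6E,10E,14E,18S,19Z)-20-[2-chloro-5-(triisopropylsilyloxy)phenyl]-2-[(3E)-4,8-dimethylnona-3,7-dien-1-yl]-18-hydroxy-6,10,14,18-tetramethylicosa-2,6,10,14,19-pentaenoate | CC(C)=CCC/C(C)=C/CC/C(=C\CC/C(C)=C/CC/C(C)=C/CC/C(C)=C/CC[C@@](O)(C)/C=C\c1cc(O[Si](C(C)C)(C(C)C)C(C)C)ccc1Cl)C(=O)OC(C)(C)C | intermediate
24 | tert-butyl (2E,6E,10E,14E)-2-[(3E)-4,8-dimethylnona-3,7-dien-1-yl]-6,10,14-trimethyl-17-[(2S)-2-methyl-6-(triisopropylsilyloxy)-2H-chromen-2-yl]heptadeca-2,6,10,14-tetraenoate | CC(C)=CCC/C(C)=C/CC/C(=C\CC/C(C)=C/CC/C(C)=C/CC/C(C)=C/CC[C@@]1(C)C=Cc2cc(O[Si](C(C)C)(C(C)C)C(C)C)ccc2O1)C(=O)OC(C)(C)C | intermediate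
25 | (2E,6E,10E,14E)-2-[(3E)-4,8-dimethylnona-3,7-dien-1-yl]-6,10,14-trimethyl-17-[(2S)-2-methyl-6-(triisopropylsilyloxy)-2H-chromen-2-yl]heptadeca-2,6,10,14-tetraen-1-ol | CC(C)=CCC/C(C)=C/CC/C(=C\CC/C(C)=C/CC/C(C)=C/CC/C(C)=C/CC[C@@]1(C)C=Cc2cc(O[Si](C(C)C)(C(C)C)C(C)C)ccc2O1)CO | intermediate
26 | (2S)-2-[(3E,7E,11E,15E,19E)-16-(hydroxymethyl)-4,8,12,20,24-pentamethylpentacosa-3,7,11,15,19,23-hexaen-1-yl]-2-methyl-2H-chromen-6-ol | CC(C)=CCC/C(C)=C/CC/C(=C\CC/C(C)=C/CC/C(C)=C/CC/C(C)=C/CC[C@@]1(C)C=Cc2cc(O)ccc2O1)CO | target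

**Step count and risks**

Total step count: 17. Longest linear sequence: 11 steps (6 → 7 → 9 → 10 → 11 → 12 → 13 → 22 → 23 → 24 → 25 → 26, i.e. steps 4–9 and 13–17).

Steps most likely to fail:

1. Step 13. The aryl-conjugated lithiated carbamate may lose configurational integrity before it is borylated, and the organolithium may attack the aryl chloride or the enoate instead of boron. The fallback sets out from 13 and returns to the route at 22. Commercial (R)-4-(trimethylsilyl)but-3-yn-2-ol F1 would be carbamoylated (i-Pr2NCOCl, Et3N) to its diisopropylcarbamate F2, the silyl-capped carbamate type for which this lithiation–borylation is best established. Lithiation (s-BuLi, Et2O, −78 °C), borylation with 13, 1,2-shift and oxidation (H2O2, aq NaOH) would give the silylated tertiary propargylic alcohol F3. K2CO3 in MeOH would then give the terminal alkynol F4, and Sonogashira coupling of F4 with aryl iodide 15 (Pd(PPh3)2Cl2, CuI, Et3N) would give 22. The arene is joined only after the stereocenter exists, so neither an aryl chloride nor an aryl-conjugated anion meets the organolithium.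

2. Step 15. Oxidative addition into the electron-rich aryl chloride may be slow and C–O reductive elimination from the hindered tertiary alkoxide sluggish, so that hydrodechlorination or ionisation of the allylic alcohol wins. The fallback sets out from 23 and returns at 25, closing the ring by aryne capture instead of reductive elimination. Reduction of 23 with i-Bu2AlH would give the diol F5. Excess lithium 2,2,6,6-tetramethylpiperidide in THF (−78 °C to 0 °C) would deprotonate both hydroxyls and the only ring hydrogen ortho to chlorine. Loss of LiCl would give the 1,2-didehydroarene F6 (not isolated), which the tethered tertiary alkoxide should capture at the former C–Cl carbon through a six-membered ring. Protonation on work-up would give 25.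

3. Step 9. The alkoxide/α-boryl carbanion medium may deconjugate or isomerise the enoate, and the carbanion may attack in the SN2' sense. The fallback sets out from 12 and returns at 13, inserting C1' by Matteson homologation. Pd2(dba)3-catalysed borylation of 12 with B2pin2 (THF, 60 °C) would give the linear allylic boronic ester F7. Chloromethyllithium generated in its presence (BrCH2Cl, n-BuLi, THF, −78 °C to rt) would form the boronate and insert CH2 into the C–B bond by 1,2-shift, giving 13.

Further compounds
F1 | step 13 | (R)-4-(trimethylsilyl)but-3-yn-2-ol | C[C@@H](O)C#C[Si](C)(C)C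
F2 | step 13 | (R)-4-(trimethylsilyl)but-3-yn-2-yl N,N-diisopropylcarbamate | C[C@@H](OC(=O)N(C(C)C)C(C)C)C#C[Si](C)(C)C
F3 | step 13 | tert-butyl (2E,6E,10E,14E,18S)-2-[(3E)-4,8-dimethylnona-3,7-dien-1-yl]-18-hydroxy-6,10,14,18-tetramethyl-20-(trimethylsilyl)icosa-2,6,10,14-tetraen-19-ynoate | CC(C)=CCC/C(C)=C/CC/C(=C\CC/C(C)=C/CC/C(C)=C/CC/C(C)=C/CC[C@@](O)(C)C#C[Si](C)(C)C)C(=O)OC(C)(C)C
F4 | step 13 | tert-butyl (2E,6E,10E,14E,18S)-2-[(3E)-4,8-dimethylnona-3,7-dien-1-yl]-18-hydroxy-6,10,14,18-tetramethylicosa-2,6,10,14-tetraen-19-ynoate | CC(C)=CCC/C(C)=C/CC/C(=C\CC/C(C)=C/CC/C(C)=C/CC/C(C)=C/CC[C@@](O)(C)C#C)C(=O)OC(C)(C)C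
F5 | step 15 | (2E,6E,10E,14E,18S,19Z)-20-[2-chloro-5-(triisopropylsilyloxy)phenyl]-2-[(3E)-4,8-dimethylnona-3,7-dien-1-yl]-6,10,14,18-tetramethylicosa-2,6,10,14,19-pentaene-1,18-diol | CC(C)=CCC/C(C)=C/CC/C(=C\CC/C(C)=C/CC/C(C)=C/CC/C(C)=C/CC[C@@](O)(C)/C=C\c1cc(O[Si](C(C)C)(C(C)C)C(C)C)ccc1Cl)CO
F6 | step 15 | dilithium dialkoxide of the 1,2-didehydroarene formed from F5 by loss of HCl (aryne, not isolated) | CC(C)=CCC/C(C)=C/CC/C(=C\CC/C(C)=C/CC/C(C)=C/CC/C(C)=C/CC[C@@](O[Li])(C)/C=C\C1=CC(O[Si](C(C)C)(C(C)C)C(C)C)=CC#C1)CO[Li]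
F7 | step 9 | tert-butyl (2E,6E,10E,14E)-2-[(3E)-4,8-dimethylnona-3,7-dien-1-yl]-6,10,14-trimethyl-16-(4,4,5,5-tetramethyl-1,3,2-dioxaborolan-2-yl)hexadeca-2,6,10,14-tetraenoate | CC(C)=CCC/C(C)=C/CC/C(=C\CC/C(C)=C/CC/C(C)=C/CC/C(C)=C/CB1OC(C)(C)C(C)(C)O1)C(=O)OC(C)(C)C
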